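**Plan**
Numbering: lactone C2 (C=O), C3, C4, C5 (OCH2); ring A = 2,4-dihydroxy-3-methoxyphenyl on C7'; ring B = guaiacyl on C7.
Enabling feature: ring A is a 4-alkylated 2-methoxyresorcinol whose 2'-OH ends the six-atom chain O2'–C2'–C1'–C7'–C3–C2, so ring A, C7' and the C3–C2 acyl unit are a masked 7-hydroxy-8-methoxycoumarin.
Retrosynthesis: shift the acyl group from the C5 oxygen to O2' and desaturate C3–C7' to a coumarin; cut ring A–C7' and O2'–C2 together (Pechmann); then C3–C7' (formylation); then C4–C7 (Stobbe).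
Forward: Stobbe chain assembly, butyrolactone, tosylation of ring B, formylation; the coumarin ring then closes as the butyrolactone opens, and the butyrolactone re-forms after the double bond is saturated.
Stereochemistry: C4 (R) comes from rhodium-catalysed asymmetric hydrogenation of the Stobbe half-ester; C3 (R) comes from base equilibration to the trans lactone.

Key step: step 6

Assumption: with [Rh(cod)2]BF4 the (S,S) antipode of Et-DuPhos is taken to give the (R) half-ester 4, as for related Stobbe-derived itaconate half-esters; if the sense proves opposite, the (R,R) ligand is used.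

**Route**

Step 1
Reactants: 1 vanillin; 2 dimethyl succinate
Product: 3 (E)-4-(4-hydroxy-3-methoxyphenyl)-3-(methoxycarbonyl)but-3-enoic acid
Conditions: LiOMe (3 equiv), MeOH, reflux; then 2 M HCl
Reagents that add atoms: none
Why: Stobbe condensation, in which the succinate enolate adds to the aldehyde and the sequence ends irreversibly at the carboxylate of the E alkylidene half-ester with the free acid on the CH2 arm; excess LiOMe covers the phenol.

Step 2
Reactants: 3 (E)-4-(4-hydroxy-3-methoxyphenyl)-3-(methoxycarbonyl)but-3-enoic acid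
Product: 4 (3R)-4-(4-hydroxy-3-methoxyphenyl)-3-(methoxycarbonyl)butanoic acid
Conditions: H2 (5 bar), [Rh(cod)2]BF4 (1 mol%), (S,S)-Et-DuPhos (1.1 mol%), NaOMe (10 mol%), MeOH, rt
Reagents that add atoms: none
Why: Rhodium–bisphosphine asymmetric hydrogenation of a Stobbe-type itaconate half-ester, a well-precedented substrate class in which the carboxylate binds the metal beside the alkene; the chiral ligand selects the alkene face and so should set the one stereocentre (later C4) as R.

Step 3
Reactants: 4 (3R)-4-(4-hydroxy-3-methoxyphenyl)-3-(methoxycarbonyl)butanoic acid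
Product: 6 (4R)-4-(4-hydroxy-3-methoxybenzyl)oxolan-2-one, via hydroxy acid 5 (not isolated)
Conditions: KOH (2 equiv), EtOH, 0 °C; Ca(BH4)2 (from CaCl2 and NaBH4), EtOH, −10 °C → rt; then 2 M HCl, rt
Reagents that add atoms: none
Why: Chemoselective borohydride reduction of the methyl ester beside an inert carboxylate salt, followed by acid-promoted gamma-lactonization of the hydroxy acid; the stereocentre is not touched.

Step 4
Reactants: 6 (4R)-4-(4-hydroxy-3-methoxybenzyl)oxolan-2-one
Product: 7 (4R)-4-(3-methoxy-4-tosyloxybenzyl)oxolan-2-one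
Conditions: TsCl, Et3N, DMAP (cat.), CH2Cl2, 0 °C → rt
Reagents that add atoms: p-toluenesulfonyl chloride, Cc1ccc(cc1)S(Cl)(=O)=O
Why: O-Sulfonylation of the phenol; the aryl sulfonate should withstand the strong acid of step 6 and the hydrogenation of step 7, and it lowers the nucleophilicity of ring B.

Step 5
Reactants: 7 (4R)-4-(3-methoxy-4-tosyloxybenzyl)oxolan-2-one; 8 ethyl formate
Product: 9 (4R)-3-(hydroxymethylene)-4-(3-methoxy-4-tosyloxybenzyl)oxolan-2-one
Conditions: NaH (2.2 equiv), HCO2Et (5 equiv), EtOH (cat.), THF, 0 °C → rt; then cold 1 M HCl; used crude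
Reagents that add atoms: none
Why: Crossed Claisen condensation (C-formylation) of the lactone enolate with ethyl formate, driven by formation of the stabilized sodium enolate of the formyl lactone; C4 bears no acidic hydrogen and should keep its configuration, and the aryl sulfonate should tolerate ethoxide at this temperature.

Step 6
Reactants: 9 (4R)-3-(hydroxymethylene)-4-(3-methoxy-4-tosyloxybenzyl)oxolan-2-one; 10 2-methoxyresorcinol
Product: 12 7-hydroxy-3-[(2R)-1-hydroxy-3-(3-methoxy-4-tosyloxyphenyl)propan-2-yl]-8-methoxycoumarin, via arylidene lactone 11 (not isolated)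
Conditions: 10 (1.5 equiv), MeSO3H/CH2Cl2 (1:2), 0 °C → rt
Reagents that add atoms: none
Why: Pechmann condensation with an alpha-formyl lactone as the 1,3-dielectrophile: the protonated formyl carbon of 9 attacks the carbon of 10 that is ortho to one hydroxyl and para to the other (Friedel–Crafts hydroxyalkylation) and loss of water gives arylidene lactone 11. Acid interconverts the alkene isomers of 11 through the para-hydroxybenzylic cation, and in the Z isomer the ortho hydroxyl attacks the lactone carbonyl in a 6-exo-trig acyl substitution that closes the pyranone ring and expels the C5 oxygen as the primary alcohol. The closest known reactions are the Pechmann condensations of resorcinols with alpha-acyl butyrolactones, which deliver 3-(2-hydroxyethyl)coumarins. No stereocentre is formed, since C3 becomes trigonal and C4, which has no acidic hydrogen, is carried through with its R configuration. Regiochemistry needs no control because the two reactive carbons of 10 are equivalent by symmetry; the chemoselectivity required is attack by 10 in preference to cyclization of the formyl carbon onto ring B, and the sulfonate, which withdraws electron density from ring B, together with the much higher nucleophilicity of the resorcinol should secure it. The aromatic coumarin is the thermodynamic resting state as long as the C3–C7' double bond is present, so the acyl group should stay on the phenol oxygen until step 7.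

Step 7
Reactants: 12 7-hydroxy-3-[(2R)-1-hydroxy-3-(3-methoxy-4-tosyloxyphenyl)propan-2-yl]-8-methoxycoumarin
Product: 13 7-hydroxy-3-[(2R)-1-hydroxy-3-(3-methoxy-4-tosyloxyphenyl)propan-2-yl]-8-methoxy-3,4-dihydrocoumarin (C3 epimers)
Conditions: H2 (5 bar), Pd/C (10%), EtOAc/AcOH (4:1), 50 °C; used crude
Reagents that add atoms: none
Why: Heterogeneous catalytic hydrogenation of the coumarin C3–C4 double bond to the 3,4-dihydrocoumarin, a standard transformation that leaves the aryl sulfonate and the arenes alone; the new ring carbon stereocentre forms without useful control and is corrected in step 8.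

Step 8
Reactants: 13 7-hydroxy-3-[(2R)-1-hydroxy-3-(3-methoxy-4-tosyloxyphenyl)propan-2-yl]-8-methoxy-3,4-dihydrocoumarin (C3 epimers)
Product: 15 (3R,4R)-3-(2,4-dihydroxy-3-methoxybenzyl)-4-(3-methoxy-4-tosyloxybenzyl)oxolan-2-one, via cis-lactone 14 (not isolated)
Conditions: DBU (4 equiv), MeCN, 70 °C, Ar; then 1 M HCl
Reagents that add atoms: none
Why: Intramolecular transesterification (lactone-to-lactone acyl transfer) in which the primary alcohol attacks the activated aryl ester in a 5-exo-trig mode and frees the 2'-phenol to give the more stable butyrolactone, after which DBU equilibrates the alpha centre through the enolate, so C3 (R) should be set under thermodynamic control trans to the fixed C4 substituent, as in the known cis-to-trans isomerization of dibenzylbutyrolactones.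

Step 9
Reactants: 15 (3R,4R)-3-(2,4-dihydroxy-3-methoxybenzyl)-4-(3-methoxy-4-tosyloxybenzyl)oxolan-2-one
Product: 17 (3R,4R)-3-(2,4-dihydroxy-3-methoxybenzyl)-4-(4-hydroxy-3-methoxybenzyl)oxolan-2-one (target), via seco acid 16 (not isolated)
Conditions: KOH (10 equiv), H2O/1,4-dioxane (1:1), 90 °C, Ar; then 2 M HCl to pH 1, rt
Reagents that add atoms: none
Why: Alkaline hydrolysis of the aryl sulfonate (hydroxide attacks sulfur, so no alkylating by-product arises) with concurrent saponification of the lactone to a carboxylate that cannot epimerize, followed by acid-promoted gamma-lactonization of the hydroxy acid with both stereocentres unchanged.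

**Compound list**
1 | vanillin (4-hydroxy-3-methoxybenzaldehyde) | COc1cc(C=O)ccc1O | starting material
2 | dimethyl succinate | COC(=O)CCC(=O)OC | starting material
3 | (E)-4-(4-hydroxy-3-methoxyphenyl)-3-(methoxycarbonyl)but-3-enoic acid | COC(=O)/C(=C/c1ccc(O)c(OC)c1)CC(=O)O | intermediate
4 | (3R)-4-(4-hydroxy-3-methoxyphenyl)-3-(methoxycarbonyl)butanoic acid | COC(=O)[C@H](Cc1ccc(O)c(OC)c1)CC(=O)O | intermediate
5 | (3R)-3-(hydroxymethyl)-4-(4-hydroxy-3-methoxyphenyl)butanoic acid (hydroxy acid, not isolated) | OC[C@H](Cc1ccc(O)c(OC)c1)CC(=O)O | intermediate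
6 | (4R)-4-(4-hydroxy-3-methoxybenzyl)oxolan-2-one | O=C1C[C@@H](Cc2ccc(O)c(OC)c2)CO1 | intermediate
7 | (4R)-4-(3-methoxy-4-tosyloxybenzyl)oxolan-2-one | O=C1C[C@@H](Cc2ccc(OS(=O)(=O)c3ccc(C)cc3)c(OC)c2)CO1 | intermediate
8 | ethyl formate | CCOC=O | starting material
9 | (4R)-3-(hydroxymethylene)-4-(3-methoxy-4-tosyloxybenzyl)oxolan-2-one (enol geometry labile, drawn Z; in equilibrium with the formyl tautomer) | O/C=C1\C(=O)OC[C@@H]1Cc1ccc(OS(=O)(=O)c2ccc(C)cc2)c(OC)c1 | intermediate
10 | 2-methoxyresorcinol (2-methoxybenzene-1,3-diol) | COc1c(O)cccc1O | starting material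
11 | (4R)-3-(2,4-dihydroxy-3-methoxybenzylidene)-4-(3-methoxy-4-tosyloxybenzyl)oxolan-2-one (arylidene lactone, alkene isomers, not isolated) | O=C1OC[C@H](Cc2ccc(OS(=O)(=O)c3ccc(C)cc3)c(OC)c2)C1=Cc1ccc(O)c(OC)c1O | intermediate
12 | 7-hydroxy-3-[(2R)-1-hydroxy-3-(3-methoxy-4-tosyloxyphenyl)propan-2-yl]-8-methoxycoumarin | O=c1oc2c(OC)c(O)ccc2cc1[C@H](CO)Cc1ccc(OS(=O)(=O)c2ccc(C)cc2)c(OC)c1 | intermediate
13 | 7-hydroxy-3-[(2R)-1-hydroxy-3-(3-methoxy-4-tosyloxyphenyl)propan-2-yl]-8-methoxy-3,4-dihydrocoumarin (C3 epimers) | O=C1Oc2c(OC)c(O)ccc2CC1[C@H](CO)Cc1ccc(OS(=O)(=O)c2ccc(C)cc2)c(OC)c1 | intermediate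
14 | (3S,4R)-3-(2,4-dihydroxy-3-methoxybenzyl)-4-(3-methoxy-4-tosyloxybenzyl)oxolan-2-one (cis-lactone, not isolated) | COc1cc(C[C@H]2COC(=O)[C@H]2Cc2ccc(O)c(OC)c2O)ccc1OS(=O)(=O)c1ccc(C)cc1 | intermediate
15 | (3R,4R)-3-(2,4-dihydroxy-3-methoxybenzyl)-4-(3-methoxy-4-tosyloxybenzyl)oxolan-2-one (trans) | COc1cc(C[C@H]2COC(=O)[C@@H]2Cc2ccc(O)c(OC)c2O)ccc1OS(=O)(=O)c1ccc(C)cc1 | intermediate
16 | (2R,3R)-2-(2,4-dihydroxy-3-methoxybenzyl)-4-hydroxy-3-(4-hydroxy-3-methoxybenzyl)butanoic acid (seco acid, present as its potassium salt, not isolated) | COc1cc(C[C@@H](CO)[C@@H](Cc2ccc(O)c(OC)c2O)C(=O)O)ccc1O | intermediate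
17 | (3R,4R)-3-(2,4-dihydroxy-3-methoxybenzyl)-4-(4-hydroxy-3-methoxybenzyl)oxolan-2-one (CNP0352334.1) | COc1cc(C[C@H]2COC(=O)[C@@H]2Cc2ccc(O)c(OC)c2O)ccc1O | target

**Step count**
Total step count: 9.
Longest linear sequence: 9 steps (1 → 17).

**Steps most likely to fail**

Step 6. The formyl carbon may cyclize onto ring B instead of meeting 10, the benzylic cation may capture a second molecule of 10, or the formyl group may be lost in acid before arylation. The fallback sets out from 7 (the arene partner is drawn from 10) and returns at 15; it gives up the coumarin detour. Compound 10 is benzylated (BnBr, K2CO3, DMF) to 1,3-bis(benzyloxy)-2-methoxybenzene F1. Vilsmeier–Haack formylation (POCl3, DMF) then gives 2,4-bis(benzyloxy)-3-methoxybenzaldehyde F2. The lithium enolate of 7 (LiN(iPr)2, THF, −78 °C) should add to F2 anti to the C4 benzyl group, giving the trans aldol (3S,4R)-3-[[2,4-bis(benzyloxy)-3-methoxyphenyl](hydroxy)methyl]-4-(3-methoxy-4-tosyloxybenzyl)oxolan-2-one F3 as carbinol epimers. Hydrogenolysis (H2, Pd/C, AcOH, cat. HClO4) removes the benzylic hydroxyl and both benzyl ethers and should deliver 15.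

Step 8. Equilibration at C3 may stay incomplete because the liberated phenoxides buffer the amidine base, or the acyl group may return to the 2'-oxygen. The fallback sets out from 13 and returns at 15. BnBr with K2CO3 in DMF benzylates the phenols as they are released, which makes the acyl transfer irreversible and gives (4R)-3-[2,4-bis(benzyloxy)-3-methoxybenzyl]-4-(3-methoxy-4-tosyloxybenzyl)oxolan-2-one F4 as C3 epimers. With no acidic hydroxyl left, catalytic KOt-Bu in t-BuOH/THF at rt should equilibrate C3 to the trans lactone (3R,4R)-3-[2,4-bis(benzyloxy)-3-methoxybenzyl]-4-(3-methoxy-4-tosyloxybenzyl)oxolan-2-one F5. Hydrogenolysis (H2, Pd/C, EtOAc) then gives 15.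

Step 7. Saturation of the hindered, electron-rich trisubstituted C3–C4 double bond may be slow or incomplete, or the catalyst may be deactivated. The fallback sets out from 12 and returns at 15. Acetylation (Ac2O, pyridine, DMAP) gives 7-acetoxy-3-[(2R)-1-acetoxy-3-(3-methoxy-4-tosyloxyphenyl)propan-2-yl]-8-methoxycoumarin F6, whose acylated 7-oxygen no longer feeds electron density into the double bond. Hydrogenation (H2, Pd/C, EtOAc) gives the dihydrocoumarin diacetate F7 as C3 epimers. K2CO3 in MeOH at rt removes both acetates, and the freed primary alcohol takes over the acyl group to give the mixture of 14 and 15, which DBU as in step 8 converges on 15.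

Further compounds
F1 | step 6 | 1,3-bis(benzyloxy)-2-methoxybenzene | COc1c(OCc2ccccc2)cccc1OCc1ccccc1
F2 | step 6 | 2,4-bis(benzyloxy)-3-methoxybenzaldehyde | COc1c(OCc2ccccc2)ccc(C=O)c1OCc1ccccc1
F3 | step 6 | (3S,4R)-3-[[2,4-bis(benzyloxy)-3-methoxyphenyl](hydroxy)methyl]-4-(3-methoxy-4-tosyloxybenzyl)oxolan-2-one (carbinol epimers) | COc1cc(C[C@H]2COC(=O)[C@@H]2C(O)c2ccc(OCc3ccccc3)c(OC)c2OCc2ccccc2)ccc1OS(=O)(=O)c1ccc(C)cc1
F4 | step 8 | (4R)-3-[2,4-bis(benzyloxy)-3-methoxybenzyl]-4-(3-methoxy-4-tosyloxybenzyl)oxolan-2-one (C3 epimers) | COc1cc(C[C@H]2COC(=O)C2Cc2ccc(OCc3ccccc3)c(OC)c2OCc2ccccc2)ccc1OS(=O)(=O)c1ccc(C)cc1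
F5 | step 8 | (3R,4R)-3-[2,4-bis(benzyloxy)-3-methoxybenzyl]-4-(3-methoxy-4-tosyloxybenzyl)oxolan-2-one | COc1cc(C[C@H]2COC(=O)[C@@H]2Cc2ccc(OCc3ccccc3)c(OC)c2OCc2ccccc2)ccc1OS(=O)(=O)c1ccc(C)cc1
F6 | step 7 | 7-acetoxy-3-[(2R)-1-acetoxy-3-(3-methoxy-4-tosyloxyphenyl)propan-2-yl]-8-methoxycoumarin | O=c1oc2c(OC)c(OC(C)=O)ccc2cc1[C@H](COC(C)=O)Cc1ccc(OS(=O)(=O)c2ccc(C)cc2)c(OC)c1
F7 | step 7 | 7-acetoxy-3-[(2R)-1-acetoxy-3-(3-methoxy-4-tosyloxyphenyl)propan-2-yl]-8-methoxy-3,4-dihydrocoumarin (C3 epimers) | O=C1Oc2c(OC)c(OC(C)=O)ccc2CC1[C@H](COC(C)=O)Cc1ccc(OS(=O)(=O)c2ccc(C)cc2)c(OC)c1
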